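## Retrosynthetic overview

- Target ⇐ selective C2 acetylation of a 2,3-diol acid aldehyde ⇐ one-pot oxidation of the C15 and C19 carbinols of a tetraol ⇐ hydride reduction of a 2-hydroxy-3-keto ester ⇐ enolate hydroxylation of a bicyclic β-keto ester.
- Key disconnection, C4–C5 and C9–C10 in one operation: one-electron oxidation of an acyclic α-methyl β-keto ester turns the normally nucleophilic C4 into an electrophilic radical (an enolonium equivalent), which bonds to the nucleophilic alkene carbon C5. Ring A closes first, ring B second, and loss of a sulfonyl group from C7 places the alkene at C7=C8 only.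
- Stereocontrol: C13 from (R)-citronellol; C4, C5, C9 and C10 from the chair–chair cascade under an 8-phenylmenthyl ester; C2 and C3 from the rigid decalin.
- Acyclic precursor ⇐ β-keto ester dianion + allylic bromide (C1–C2) ⇐ lithiated allylic sulfone + chlorohydrin of isoprene monoxide (C6–C7) ⇐ allylic oxidation of citronellyl pivalate.

Convention: positions are cited in labdane numbering (ring A = C1–C5, C10; ring B = C5–C10; C15 = carboxyl carbon; C19 = axial carbon on C4). Enolates, carbanions, alkoxides and radicals are treated as reactive forms of the numbered compounds.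

Assumption: the (1S,2R,5S)-8-phenylmenthyl ester is taken to expose the face of the C4 radical that leads to the (4S,5S,9R,10S) decalin; if experiment shows the opposite sense, the (1R,2S,5R) alcohol is used and nothing else changes.

## Route

Step 1
Reactants: 1 (R)-(+)-β-citronellol
Product: 2 (3R)-3,7-dimethyloct-6-en-1-yl pivalate
Conditions: PivCl, pyridine, DMAP (cat.), CH2Cl2, 0 °C → rt
Reagents that add atoms: pivaloyl chloride CC(C)(C)C(Cl)=O
Why: Acylation with an acid chloride; the pivalate has no α-hydrogen, survives every base used later and is removed by LiAlH4 in step 11.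

Step 2
Reactants: 2 (3R)-3,7-dimethyloct-6-en-1-yl pivalate
Product: 3 (3R,6E)-8-hydroxy-3,7-dimethyloct-6-en-1-yl pivalate
Conditions: SeO2 (0.3 equiv), t-BuOOH (70% aq., 3 equiv), salicylic acid (0.1 equiv), CH2Cl2, rt
Reagents that add atoms: tert-butyl hydroperoxide CC(C)(C)OO (oxygen relayed by catalytic selenium dioxide O=[Se]=O)
Why: Sharpless catalytic SeO2 allylic oxidation (ene reaction, then [2,3]-sigmatropic shift) hydroxylates the (E)-methyl group of the trisubstituted alkene selectively.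

Step 3
Reactants: 3 (3R,6E)-8-hydroxy-3,7-dimethyloct-6-en-1-yl pivalate
Product: 5 (3R,6E)-3,7-dimethyl-8-(phenylsulfonyl)oct-6-en-1-yl pivalate, via allylic bromide 4 (not isolated)
Conditions: PBr3 (0.4 equiv), Et2O, −10 °C; then NaO2SPh (1.5 equiv), DMF, rt
Reagents that add atoms: phosphorus tribromide BrP(Br)Br (bromine of 4 only); sodium benzenesulfinate [Na+].[O-]S(=O)c1ccccc1
Why: SN2 bromination of the primary allylic alcohol followed by S-alkylation of the sulfinate gives the allylic sulfone with the E-alkene unchanged.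

Step 4
Reactants: 6 2-methyl-2-vinyloxirane (racemic)
Product: 7 (2E)-4-chloro-2-methylbut-2-en-1-ol
Conditions: TiCl4 (1.0 equiv), CH2Cl2, −85 °C; H2O work-up
Reagents that add atoms: titanium tetrachloride Cl[Ti](Cl)(Cl)Cl
Why: Lewis-acid-mediated SN2' opening of the vinyl epoxide by chloride gives the (E)-1,4-chlorohydrin, a known preparation of this C5 unit.

Step 5
Reactants: 5 (3R,6E)-3,7-dimethyl-8-(phenylsulfonyl)oct-6-en-1-yl pivalate; 7 (2E)-4-chloro-2-methylbut-2-en-1-ol
Product: 8 (3R,6E,10E)-12-hydroxy-3,7,11-trimethyl-8-(phenylsulfonyl)dodeca-6,10-dien-1-yl pivalate (both epimers at the sulfonyl carbon)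
Conditions: LiN(SiMe3)2 (2.1 equiv), THF–DMPU, −78 → −20 °C; AcOH quench
Reagents that add atoms: none
Why: Julia/Biellmann-type α-alkylation of the lithiated allylic sulfone by the allylic chloride (the hydroxyl rides as its lithium alkoxide); the new sulfonyl-bearing centre (C7) is destroyed in step 9, so its configuration is irrelevant.

Step 6
Reactants: 8 (3R,6E,10E)-12-hydroxy-3,7,11-trimethyl-8-(phenylsulfonyl)dodeca-6,10-dien-1-yl pivalate
Product: 9 (3R,6E,10E)-12-bromo-3,7,11-trimethyl-8-(phenylsulfonyl)dodeca-6,10-dien-1-yl pivalate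
Conditions: CBr4, PPh3, CH2Cl2, 0 °C
Reagents that add atoms: carbon tetrabromide BrC(Br)(Br)Br
Why: Appel reaction converts the primary allylic alcohol to the bromide under neutral conditions that leave sulfone, pivalate and alkenes untouched.

Step 7
Reactants: 10 (+)-8-phenylmenthol [(1S,2R,5S)-5-methyl-2-(2-phenylpropan-2-yl)cyclohexan-1-ol]; 11 ethyl 2-methyl-3-oxobutanoate (racemic)
Product: 12 (1S,2R,5S)-8-phenylmenthyl 2-methyl-3-oxobutanoate (enolisable α-centre, both epimers)
Conditions: DMAP (0.3 equiv), toluene, reflux, 4 Å MS (removal of EtOH)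
Reagents that add atoms: none
Why: DMAP-catalysed transesterification of a β-keto ester (via the acylketene) installs the recoverable chiral ester.

Step 8
Reactants: 12 (1S,2R,5S)-8-phenylmenthyl 2-methyl-3-oxobutanoate; 9 (3R,6E,10E)-12-bromo-3,7,11-trimethyl-8-(phenylsulfonyl)dodeca-6,10-dien-1-yl pivalate
Product: 13 (1S,2R,5S)-8-phenylmenthyl (6E,10E,14R)-2,6,10,14-tetramethyl-3-oxo-9-(phenylsulfonyl)-16-(pivaloyloxy)hexadeca-6,10-dienoate (epimers at chain C2 and C9)
Conditions: LiN(iPr)2 (2.2 equiv), THF, −78 → 0 °C; 9 added at −78 °C, → −20 °C; AcOH quench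
Reagents that add atoms: none
Why: Huckin–Weiler γ-alkylation of the β-keto ester dianion; the terminal carbanion attacks the allylic bromide at −78 °C faster than it removes the hindered tertiary α-sulfonyl hydrogen.

Step 9
Reactants: 13 (1S,2R,5S)-8-phenylmenthyl (6E,10E,14R)-2,6,10,14-tetramethyl-3-oxo-9-(phenylsulfonyl)-16-(pivaloyloxy)hexadeca-6,10-dienoate
Product: 14 (1S,2R,5S)-8-phenylmenthyl (4S,5S,9R,10S,13R)-3-oxo-15-(pivaloyloxy)labd-7-en-19-oate
Conditions: Mn(OAc)3·2H2O (2.5 equiv), degassed AcOH, 20 °C, slow addition of 13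
Reagents that add atoms: none
Why: Proposed new method: manganese triacetate oxidises the enol of 13 to the electrophilic α-keto-ester radical at C4 (polarity of the enolate carbon reversed), which attacks nucleophilic C5 of the trisubstituted alkene 6-endo through a chair with the two carbonyls anti (ester axial) and the face opposite the auxiliary phenyl ring exposed, setting C4 and C5; the tertiary C10 radical then closes ring B 6-endo on C9 of the E-allyl sulfone (trans fusion, equatorial side chain, setting C10 and C9), and the C8 radical expels PhSO2•, leaving the alkene at C7=C8 only; the closest known reactions are the Snider-type Mn(OAc)3 oxidative polyene cyclisation of α-methyl β-keto esters under 8-phenylmenthyl control and radical allylation by addition–fragmentation of allyl sulfones.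

Step 10
Reactants: 14 (1S,2R,5S)-8-phenylmenthyl (4S,5S,9R,10S,13R)-3-oxo-15-(pivaloyloxy)labd-7-en-19-oate
Product: 15 (1S,2R,5S)-8-phenylmenthyl (2S,4S,5S,9R,10S,13R)-2-hydroxy-3-oxo-15-(pivaloyloxy)labd-7-en-19-oate
Conditions: KN(SiMe3)2 (1.2 equiv), THF, −78 °C; 3-phenyl-2-(phenylsulfonyl)oxaziridine, −78 °C; AcOH quench
Reagents that add atoms: (±)-3-phenyl-2-(phenylsulfonyl)oxaziridine O=S(=O)(N1OC1c1ccccc1)c1ccccc1
Why: Davis enolate hydroxylation; C4 is quaternary so only the C2 enolate can form, and the oxaziridine attacks C2 anti to the axial C10 methyl and C19 ester, giving the equatorial 2-hydroxyl.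

Step 11
Reactants: 15 (1S,2R,5S)-8-phenylmenthyl (2S,4S,5S,9R,10S,13R)-2-hydroxy-3-oxo-15-(pivaloyloxy)labd-7-en-19-oate
Product: 17 (2S,3R,4R,5S,9R,10S,13R)-labd-7-ene-2,3,15,19-tetraol, via cis-diol diester 16 (not isolated)
Conditions: LiBH(s-Bu)3 (2.5 equiv), THF, −78 °C; then LiAlH4 (6 equiv), 0 → 60 °C; H2O, aq. NaOH work-up
Reagents that add atoms: none
Why: The bulky borohydride attacks C3 along the equatorial trajectory to give the axial alcohol cis to the 2-hydroxyl (as known for 4,4-disubstituted 3-keto decalins), and LiAlH4 then cleaves both esters reductively, releasing the auxiliary for recovery.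

Step 12
Reactants: 17 (2S,3R,4R,5S,9R,10S,13R)-labd-7-ene-2,3,15,19-tetraol
Product: 18 (2S,3R,4S,5S,9R,10S,13R)-2,3-dihydroxy-19-oxolabd-7-en-15-oic acid
Conditions: TEMPO (0.2 equiv), PhI(OAc)2 (3.3 equiv), MeCN–H2O 1:1, 0 °C → rt
Reagents that add atoms: water O
Why: Nitroxyl-catalysed oxidation is selective for primary alcohols; the unhindered C15 aldehyde hydrates and goes on to the acid, whereas the neopentyl, axial C19 aldehyde does not hydrate and stops.

Step 13
Reactants: 18 (2S,3R,4S,5S,9R,10S,13R)-2,3-dihydroxy-19-oxolabd-7-en-15-oic acid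
Product: 19 (2S,3R,4S,5S,9R,10S,13R)-2-acetoxy-3-hydroxy-19-oxolabd-7-en-15-oic acid (target)
Conditions: Ac2O (1.5 equiv), pyridine, CH2Cl2, 0 °C; aqueous work-up
Reagents that add atoms: acetic anhydride CC(=O)OC(C)=O
Why: Selective esterification: the equatorial C2 hydroxyl acylates far faster than the axial, neopentyl C3 hydroxyl next to quaternary C4, and any mixed anhydride at C15 hydrolyses on work-up.

## Compound list

1 | (R)-(+)-β-citronellol | CC(C)=CCC[C@@H](C)CCO | starting material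
2 | (3R)-3,7-dimethyloct-6-en-1-yl pivalate | CC(C)=CCC[C@@H](C)CCOC(=O)C(C)(C)C | intermediate
3 | (3R,6E)-8-hydroxy-3,7-dimethyloct-6-en-1-yl pivalate | OC/C(C)=C/CC[C@@H](C)CCOC(=O)C(C)(C)C | intermediate
4 | (3R,6E)-8-bromo-3,7-dimethyloct-6-en-1-yl pivalate (not isolated) | BrC/C(C)=C/CC[C@@H](C)CCOC(=O)C(C)(C)C | intermediate
5 | (3R,6E)-3,7-dimethyl-8-(phenylsulfonyl)oct-6-en-1-yl pivalate | O=S(=O)(C/C(C)=C/CC[C@@H](C)CCOC(=O)C(C)(C)C)c1ccccc1 | intermediate
6 | 2-methyl-2-vinyloxirane (racemic) | CC1(C=C)CO1 | starting material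
7 | (2E)-4-chloro-2-methylbut-2-en-1-ol | OC/C(C)=C/CCl | intermediate
8 | (3R,6E,10E)-12-hydroxy-3,7,11-trimethyl-8-(phenylsulfonyl)dodeca-6,10-dien-1-yl pivalate (C8 epimers) | OC/C(C)=C/CC(/C(C)=C/CC[C@@H](C)CCOC(=O)C(C)(C)C)S(=O)(=O)c1ccccc1 | intermediate
9 | (3R,6E,10E)-12-bromo-3,7,11-trimethyl-8-(phenylsulfonyl)dodeca-6,10-dien-1-yl pivalate (C8 epimers) | BrC/C(C)=C/CC(/C(C)=C/CC[C@@H](C)CCOC(=O)C(C)(C)C)S(=O)(=O)c1ccccc1 | intermediate
10 | (+)-8-phenylmenthol, (1S,2R,5S)-5-methyl-2-(2-phenylpropan-2-yl)cyclohexan-1-ol | O[C@H]1C[C@@H](C)CC[C@@H]1C(C)(C)c1ccccc1 | starting material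
11 | ethyl 2-methyl-3-oxobutanoate (racemic) | CCOC(=O)C(C)C(C)=O | starting material
12 | (1S,2R,5S)-8-phenylmenthyl 2-methyl-3-oxobutanoate (α-epimers) | CC(=O)C(C)C(=O)O[C@H]1C[C@@H](C)CC[C@@H]1C(C)(C)c1ccccc1 | intermediate
13 | (1S,2R,5S)-8-phenylmenthyl (6E,10E,14R)-2,6,10,14-tetramethyl-3-oxo-9-(phenylsulfonyl)-16-(pivaloyloxy)hexadeca-6,10-dienoate (epimers at chain C2 and C9) | CC(C(=O)CC/C(C)=C/CC(/C(C)=C/CC[C@@H](C)CCOC(=O)C(C)(C)C)S(=O)(=O)c1ccccc1)C(=O)O[C@H]2C[C@@H](C)CC[C@@H]2C(C)(C)c3ccccc3 | intermediate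
14 | (1S,2R,5S)-8-phenylmenthyl (4S,5S,9R,10S,13R)-3-oxo-15-(pivaloyloxy)labd-7-en-19-oate | O=C1CC[C@@]2(C)[C@H](CC[C@@H](C)CCOC(=O)C(C)(C)C)C(C)=CC[C@@H]2[C@]1(C)C(=O)O[C@H]3C[C@@H](C)CC[C@@H]3C(C)(C)c4ccccc4 | intermediate
15 | (1S,2R,5S)-8-phenylmenthyl (2S,4S,5S,9R,10S,13R)-2-hydroxy-3-oxo-15-(pivaloyloxy)labd-7-en-19-oate | O=C1[C@@H](O)C[C@@]2(C)[C@H](CC[C@@H](C)CCOC(=O)C(C)(C)C)C(C)=CC[C@@H]2[C@]1(C)C(=O)O[C@H]3C[C@@H](C)CC[C@@H]3C(C)(C)c4ccccc4 | intermediate
16 | (1S,2R,5S)-8-phenylmenthyl (2S,3R,4S,5S,9R,10S,13R)-2,3-dihydroxy-15-(pivaloyloxy)labd-7-en-19-oate (not isolated) | O[C@H]1C[C@@]2(C)[C@H](CC[C@@H](C)CCOC(=O)C(C)(C)C)C(C)=CC[C@@H]2[C@](C)(C(=O)O[C@H]3C[C@@H](C)CC[C@@H]3C(C)(C)c4ccccc4)[C@H]1O | intermediate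
17 | (2S,3R,4R,5S,9R,10S,13R)-labd-7-ene-2,3,15,19-tetraol | O[C@H]1C[C@@]2(C)[C@H](CC[C@@H](C)CCO)C(C)=CC[C@@H]2[C@](C)(CO)[C@H]1O | intermediate
18 | (2S,3R,4S,5S,9R,10S,13R)-2,3-dihydroxy-19-oxolabd-7-en-15-oic acid | O[C@H]1C[C@@]2(C)[C@H](CC[C@@H](C)CC(=O)O)C(C)=CC[C@@H]2[C@](C)(C=O)[C@H]1O | intermediate
19 | (2S,3R,4S,5S,9R,10S,13R)-2-acetoxy-3-hydroxy-19-oxolabd-7-en-15-oic acid (CNP0180877.1) | CC(=O)O[C@H]1C[C@@]2(C)[C@H](CC[C@@H](C)CC(=O)O)C(C)=CC[C@@H]2[C@](C)(C=O)[C@H]1O | target

## Step count and risks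

Total steps: 13 (two one-step side branches, steps 4 and 7). Longest linear sequence: 11 (steps 1, 2, 3, 5, 6, 8, 9, 10, 11, 12, 13).

Most likely to fail:

Step 9. The expelled sulfonyl radical can shift the allyl sulfone of unreacted 13 or add to alkenes, enolisation of the α-methyl keto ester by manganese triacetate is slow, and auxiliary control may be modest. Fallback, setting out from 13 and returning at 14: brominate C4 with N-bromosuccinimide and catalytic Mg(ClO4)2 to give the α-bromo keto ester F1. Then generate the same C4 radical reductively in a tin chain with Bu3Sn–SnBu3 under visible light in benzene. The tributyltin radical abstracts bromine, the cascade runs as before, and the sulfonyl radical is captured at once by the ditin, which regenerates the chain carrier. This removes both the stoichiometric oxidant and free PhSO2• and delivers 14.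

Step 11. Equatorial hydride delivery to C3 has to pass the axial C19 ester and could give the equatorial (trans) alcohol, and the hot LiAlH4 stage could trigger retro-aldol cleavage. Fallback, setting out from 14 and returning at 17; it replaces reagent control by hydroxyl-directed hydride delivery:
- Mask the ketone of 14 with TBSOTf and Et3N as the silyl enol ether F2.
- Cleave both esters with LiAlH4 to the 15,19-diol enol ether F3.
- Carry out a Rubottom oxidation with dimethyldioxirane (1 equiv, −78 °C); the enol ether reacts far faster than the C7 alkene, on the face anti to the axial groups, to give the 2-silyloxy ketone diol F4.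
- Reduce with Me4NBH(OAc)3 in MeCN–AcOH; the C19 carbinol binds boron and delivers hydride to the C3 face syn to C19, which can only give the axial alcohol, the 2-silyloxy triol F5.
- Remove the silyl group with Bu4NF to reach 17.

Step 12. The neopentyl C19 carbinol may oxidise no faster than the equatorial C2 carbinol, and PhI(OAc)2 could cleave the cis-diol. Fallback, setting out from 17 and returning at 18: protect the cis-2,3-diol with 2,2-dimethoxypropane and PPTS as the acetonide diol F6 (O3 and C19 are anti, so only the 2,3-ketal can form). Oxidise without restraint with TEMPO and PhI(OAc)2 in wet MeCN to the acetonide acid aldehyde F7. Remove the ketal with 80% AcOH at 40 °C to give 18.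

## Further compounds

F1 | step 9 | (1S,2R,5S)-8-phenylmenthyl (6E,10E,14R)-2-bromo-2,6,10,14-tetramethyl-3-oxo-9-(phenylsulfonyl)-16-(pivaloyloxy)hexadeca-6,10-dienoate | CC(Br)(C(=O)CC/C(C)=C/CC(/C(C)=C/CC[C@@H](C)CCOC(=O)C(C)(C)C)S(=O)(=O)c1ccccc1)C(=O)O[C@H]2C[C@@H](C)CC[C@@H]2C(C)(C)c3ccccc3
F2 | step 11 | tert-butyldimethylsilyl enol ether (C2=C3) of 14 | CC(C)(C)[Si](C)(C)OC1=CC[C@@]2(C)[C@H](CC[C@@H](C)CCOC(=O)C(C)(C)C)C(C)=CC[C@@H]2[C@]1(C)C(=O)O[C@H]3C[C@@H](C)CC[C@@H]3C(C)(C)c4ccccc4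
F3 | step 11 | 3-(tert-butyldimethylsilyloxy)labda-2,7-diene-15,19-diol | CC(C)(C)[Si](C)(C)OC1=CC[C@@]2(C)[C@H](CC[C@@H](C)CCO)C(C)=CC[C@@H]2[C@]1(C)CO
F4 | step 11 | 2-(tert-butyldimethylsilyloxy)-15,19-dihydroxylabd-7-en-3-one | O=C1[C@@H](O[Si](C)(C)C(C)(C)C)C[C@@]2(C)[C@H](CC[C@@H](C)CCO)C(C)=CC[C@@H]2[C@]1(C)CO
F5 | step 11 | 2-(tert-butyldimethylsilyloxy)labd-7-ene-3,15,19-triol (axial 3-OH) | CC(C)(C)[Si](C)(C)O[C@H]1C[C@@]2(C)[C@H](CC[C@@H](C)CCO)C(C)=CC[C@@H]2[C@](C)(CO)[C@H]1O
F6 | step 12 | 2,3-O-isopropylidene-labd-7-ene-2,3,15,19-tetraol | CC1(C)O[C@H]2C[C@@]3(C)[C@H](CC[C@@H](C)CCO)C(C)=CC[C@@H]3[C@](C)(CO)[C@H]2O1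
F7 | step 12 | 2,3-O-isopropylidene-2,3-dihydroxy-19-oxolabd-7-en-15-oic acid | CC1(C)O[C@H]2C[C@@]3(C)[C@H](CC[C@@H](C)CC(=O)O)C(C)=CC[C@@H]3[C@](C)(C=O)[C@H]2O1
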